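The trap in these flasks is to expect that a slow feed, by holding the intermediate low, pays in yield.

all flasks: time 10 h

| charge | substrate | partner | remark | temperature |
|---|---|---|---|---|
| spring | 0.15 M | 0.300 M (fed, over 6.0 h) | the addition at 30 °C, then warmed to 70 °C; the feed brings no volume worth counting |  |
| summer | 0.15 M | 0.300 M | everything together at the start | 70 °C |
| dusk | 0.15 M (fed, over 6.0 h) | 0.300 M | all else is in the flask from the start; the feed brings no volume worth counting | 70 °C |
| noon | 0.15 M | 0.300 M | everything together at the start at 30 °C, warmed to 70 °C at 6.0 h |  |

    intermediate → side product (k1 = 1.20 × 10⁻⁴ s⁻¹, Ea1 = 115 kJ mol⁻¹)
    target ⇌ isomer of the product (K2 = 21, k2 = 6.97 × 10⁻⁴ s⁻¹, Ea2 = 102 kJ mol⁻¹, ΔH2 = −46.0 kJ mol⁻¹)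
    partner + intermediate → target (k3 = 0.00823 M⁻¹ s⁻¹, Ea3 = 76.0 kJ mol⁻¹)
    substrate → intermediate (k4 = 5.57 × 10⁻⁴ s⁻¹, Ea4 = 104 kJ mol⁻¹)
    (constants at 70 °C)

1. which flask leads in amount of isomer of the product, in percent of the substrate charged ("all alike" within 1.5 percentage points) (spring / summer / dusk / noon / all alike)
2. how much isomer of the product is there at the end, in percent of the substrate charged: spring
3. how much isomer of the product is there at the end, in percent of the substrate charged: summer
4. how much isomer of the product is there at the end, in percent of the substrate charged: dusk
5. how much isomer of the product is there at the end, in percent of the substrate charged: noon

- the list of constants is for 70 °C, to be carried to other temperatures by the activation energies and enthalpies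

Turn the question round: for one flask to lead by 1.5 percentage points in isomer of the product, what has to differ? The target and isomer pair is an unlikely place. Those two relax to each other with a half-life of 0.264 h at 70 °C, far shorter than the 4.00 h that even the late-warmed flasks spend hot, so you can expect the pair to end at 95.5% isomer. The substrate's half-life, 0.346 h when hot, is also short against those hours. That leaves the side product peak, which has to differ by about 1.6 points.

So write the balance of substrate, the limiting reagent (0.15 M against 0.300 M of partner). Each substrate ends as side product or, using one partner, as target or isomer. Let D be the partner concentration, and let h be the rate constant of the loss to side product over that of the step to target, 0.0146 M at 70 °C. At one temperature, side product forms h / D times as fast as partner is used. This h is the even-split level, the partner concentration at which intermediate goes equally to side product and to target, and D/h is the selectivity factor. The intermediate cancels from that ratio, so at one temperature, with the partner in the flask from the start, side product = h ln(D at the start / D at the end), however the substrate arrives. That covers summer and dusk, but not spring, whose partner is fed.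

The end level of partner is its charge less the substrate plus the side product, and two rounds of substitution with it give 0.00924 M of side product, or 6.16% of the substrate. My reckoning for summer and dusk is therefore 89.6% isomer.

Spring and noon differ from these by their cold hours. At 30 °C, h falls to 0.00240 M, and in those 6.0 h I reckon that 9.34% of the substrate reacts. If that part is spared the loss at the lowest hot partner level, I put the gain at 0.78 points, less than the 1.6 points required. At its feed rate, spring's partner passes that cold level of h within 2.88 min. I expect the flasks to count as alike.

The forecast said all alike, with 89.7% for spring, 89.5% for summer, 89.5% for dusk and 89.8% for noon, holding that “feed order barely matters”.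

The flasks give 89.5% in spring, 89.6% in summer, 89.6% in dusk and 89.6% in noon, so the answer is all alike. Side product stands at 6.16% in summer and 6.16% in dusk. Put summer's end partner, 53.1% of its charge, into the rule with h and you get 6.16%.

In the neighbour like summer but kept at 85 °C, h rises to 0.0258 M and the isomer's share of the pair falls to 91.4%, so the rule gives 0.0155 M of side product, or 10.3% of the substrate, and 82.0% isomer. The computed flask holds 10.3% side product and 82.1% isomer.

(The constants used here are invented; no experiment stands behind them.)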